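**Plan**

- Retrosynthetic cuts: first the side-chain C=C (back to a C5 aldehyde and malonic acid), then together C2–C1' to the syringyl ring and C3–C9 to the hydroxymethyl carbon, last C3a–C3 and O1–C2 of the furan ring (back to 5-iodovanillin and an acetylene).
- Enabling feature: the syringyl ring on C2 and C9 on C3 are neighbours on the dihydrofuran ring, so they sit on the two carbons of the enol-ether C2=C3 bond of a 7-methoxybenzofuran that already carries the C5 carbon.
- Forward order: the benzofuran ring is made first; aryl group and ester carbon are then added across C2=C3 in one palladium-catalysed three-component step that closes no ring; the acrylic acid is built afterwards and the phenol is freed last.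
- Stereochemistry: C2 comes from the chiral bisphosphine on palladium; C3 is delivered cis by syn addition and is turned trans by methoxide epimerisation of the ester; the E alkene comes from the decarboxylative condensation.
- Protecting groups: the syringyl phenol is a MOM ether (inert to palladium, methoxide, hydride and hot amine, removed by acid at the end) and the aldehyde is a dioxolane.

Key step: step 6

Assumption: which antipode of BINAP leads to 2S cannot be assigned in advance; a first run would show the sense of induction, and the antipode that gives 2S is used in step 6.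

**Route**

Step 1
Reactants: 1 5-iodovanillin; 2 trimethylsilylacetylene
Product: 4 7-methoxy-2-(trimethylsilyl)-1-benzofuran-5-carbaldehyde, via alkynylphenol 3 (not isolated)
Conditions: Pd(PPh3)2Cl2 (3 mol%), CuI (5 mol%), Et3N, DMF, 25 °C then 70 °C
Reagents that add atoms: none
Why: Sonogashira coupling at the aryl iodide is followed in the same pot by 5-endo-dig addition of the ortho phenoxide to the metal-activated alkyne (domino coupling–cycloisomerisation of ortho-iodophenols), the para formyl group making the phenol acidic enough for Et3N.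

Step 2
Reactants: 4 7-methoxy-2-(trimethylsilyl)-1-benzofuran-5-carbaldehyde
Product: 5 7-methoxy-1-benzofuran-5-carbaldehyde
Conditions: TBAF (1.1 equiv), wet THF, 25 °C
Reagents that add atoms: none
Why: Fluoride-induced protodesilylation of a 2-silylbenzofuran, in which fluoride attacks silicon and C2 is protonated by water, should leave the aldehyde untouched.

Step 3
Reactants: 5 7-methoxy-1-benzofuran-5-carbaldehyde
Product: 6 2-(7-methoxy-1-benzofuran-5-yl)-1,3-dioxolane
Conditions: ethylene glycol, p-TsOH (cat.), toluene, reflux, Dean–Stark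
Reagents that add atoms: ethylene glycol OCCO
Why: Acid-catalysed acetalisation with azeotropic removal of water shields the aldehyde from methoxide and hydride later and takes its electron-withdrawing pull off the enol-ether double bond.

Step 4
Reactants: 7 2,6-dimethoxyphenol
Product: 8 4-iodo-2,6-dimethoxyphenol
Conditions: I2 (1.05 equiv), NaHCO3, THF–H2O, 0 °C
Reagents that add atoms: iodine II
Why: Electrophilic aromatic iodination of the phenoxide should go to its free para position C4, since both ortho positions carry methoxy groups.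

Step 5
Reactants: 8 4-iodo-2,6-dimethoxyphenol
Product: 9 5-iodo-1,3-dimethoxy-2-(methoxymethoxy)benzene
Conditions: MOMCl, iPr2NEt, CH2Cl2, 0 → 25 °C
Reagents that add atoms: chloromethyl methyl ether COCCl
Why: Williamson-type O-alkylation of the phenol with chloromethyl methyl ether gives the MOM acetal.

Step 6
Reactants: 6 2-(7-methoxy-1-benzofuran-5-yl)-1,3-dioxolane; 9 5-iodo-1,3-dimethoxy-2-(methoxymethoxy)benzene
Product: 10 methyl (2S,3R)-2-[3,5-dimethoxy-4-(methoxymethoxy)phenyl]-5-(1,3-dioxolan-2-yl)-7-methoxy-2,3-dihydro-1-benzofuran-3-carboxylate (2,3-cis)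
Conditions: Pd(OAc)2 (10 mol%), BINAP (12 mol%, the enantiomer that gives (2S,3R)-10), iPr2NEt (2 equiv), MeOH (5 equiv), CO (about 0.1 atm in N2), toluene, 80 °C, 9 (1.5 equiv) added slowly
Reagents that add atoms: carbon monoxide [C-]#[O+]; methanol CO
Why: Proposed new method: zerovalent palladium formed in the flask inserts into the C–I bond of 9, the divalent aryl palladium adds syn across the enol-ether bond C2=C3 of 6 with the aryl group going to C2 (the regiochemistry seen in Heck arylation of benzofurans and of 2,3-dihydrofuran), and the benzylic C3 palladium, which has no syn beta hydrogen (H2 is anti, C3a carries none), inserts CO with retention and the acyl palladium is cleaved by methanol. The closest known reactions are the intramolecular dearomative Heck/carbonylation dominoes of indoles and benzofurans with tethered aryl halides and the intermolecular asymmetric Heck arylation of 2,3-dihydrofuran; the intermolecular three-component version on a benzofuran is not known. The step closes no ring and only breaks the aromaticity of the furan half of the benzofuran. C2 is set by the chiral bisphosphine in the enantioface-determining migratory insertion, and C3 follows from it because syn carbopalladation and stereoretentive CO insertion place aryl and ester cis. The step needs the benzofuran to insert before the aryl palladium is carbonylated to the aryl ester, which the low CO pressure, the small amount of methanol and the slow addition of 9 are meant to secure. It also needs the C3 palladium to take up CO before the ring rearomatises to the 2-arylbenzofuran, which the missing syn beta hydrogen of the substrate and the hindered amine base should secure.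

Step 7
Reactants: 10 the cis ester
Product: 11 methyl (2S,3S)-2-[3,5-dimethoxy-4-(methoxymethoxy)phenyl]-5-(1,3-dioxolan-2-yl)-7-methoxy-2,3-dihydro-1-benzofuran-3-carboxylate (2,3-trans)
Conditions: NaOMe (0.3 equiv), MeOH–THF, 0 → 25 °C
Reagents that add atoms: none
Why: Thermodynamic epimerisation through the ester enolate, a known operation on cis-2-aryl-2,3-dihydrobenzofuran-3-carboxylates, should reprotonate C3 so that the ester is trans to the C2 aryl group, while C2, which has no acidic hydrogen, keeps its configuration.

Step 8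
Reactants: 11 the trans ester
Product: 12 [(2S,3R)-2-[3,5-dimethoxy-4-(methoxymethoxy)phenyl]-5-(1,3-dioxolan-2-yl)-7-methoxy-2,3-dihydro-1-benzofuran-3-yl]methanol (2,3-trans)
Conditions: LiBH4, THF, 0 → 25 °C
Reagents that add atoms: none
Why: Chemoselective hydride reduction of the ester to the primary alcohol leaves both acetals intact, and C3 can no longer epimerise once the carbonyl is gone.

Step 9
Reactants: 12 the trans alcohol
Product: 13 (2S,3R)-2-[3,5-dimethoxy-4-(methoxymethoxy)phenyl]-3-(hydroxymethyl)-7-methoxy-2,3-dihydro-1-benzofuran-5-carbaldehyde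
Conditions: PPTS (cat.), acetone–H2O, 25 °C
Reagents that add atoms: water O
Why: Mild acid-catalysed acetal hydrolysis should cleave the dioxolane of an electron-rich benzaldehyde far faster than the aryl MOM ether, which is kept for the next step.

Step 10
Reactants: 13 the aldehyde; 14 malonic acid
Product: 16 (2E)-3-[(2S,3R)-2-[3,5-dimethoxy-4-(methoxymethoxy)phenyl]-3-(hydroxymethyl)-7-methoxy-2,3-dihydro-1-benzofuran-5-yl]prop-2-enoic acid, via arylidenemalonic acid 15 (not isolated)
Conditions: pyridine, piperidine (cat.), 90 °C
Reagents that add atoms: none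
Why: Knoevenagel condensation and decarboxylation (Doebner modification) should give the E-cinnamic acid, and with the phenol still masked no quinone methide can form by opening of the dihydrofuran ring in the hot amine base.

Step 11
Reactants: 16 the MOM-protected acid
Product: 17 (2E)-3-[(2S,3R)-2-(4-hydroxy-3,5-dimethoxyphenyl)-3-(hydroxymethyl)-7-methoxy-2,3-dihydro-1-benzofuran-5-yl]prop-2-enoic acid (target)
Conditions: 3 M aq. HCl, THF, 40 °C
Reagents that add atoms: none
Why: Acid hydrolysis of the MOM acetal frees the phenol, and because 2,3-trans is the thermodynamically preferred arrangement, even a reversible ionisation of the benzylic C2–O1 bond would re-close to the same isomer with C3 unchanged.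

**Compound list**

1 | 5-iodovanillin (4-hydroxy-3-iodo-5-methoxybenzaldehyde) | COc1cc(C=O)cc(I)c1O | starting material
2 | trimethylsilylacetylene | C[Si](C)(C)C#C | starting material
3 | 4-hydroxy-3-methoxy-5-[(trimethylsilyl)ethynyl]benzaldehyde | COc1cc(C=O)cc(C#C[Si](C)(C)C)c1O | intermediate (not isolated)
4 | 7-methoxy-2-(trimethylsilyl)-1-benzofuran-5-carbaldehyde | COc1cc(C=O)cc2cc([Si](C)(C)C)oc12 | intermediate
5 | 7-methoxy-1-benzofuran-5-carbaldehyde | COc1cc(C=O)cc2ccoc12 | intermediate
6 | 2-(7-methoxy-1-benzofuran-5-yl)-1,3-dioxolane | COc1cc(C2OCCO2)cc2ccoc12 | intermediate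
7 | 2,6-dimethoxyphenol | COc1cccc(OC)c1O | starting material
8 | 4-iodo-2,6-dimethoxyphenol | COc1cc(I)cc(OC)c1O | intermediate
9 | 5-iodo-1,3-dimethoxy-2-(methoxymethoxy)benzene | COCOc1c(OC)cc(I)cc1OC | intermediate
10 | methyl (2S,3R)-2-[3,5-dimethoxy-4-(methoxymethoxy)phenyl]-5-(1,3-dioxolan-2-yl)-7-methoxy-2,3-dihydro-1-benzofuran-3-carboxylate (cis) | COc1cc([C@H]2Oc3c(OC)cc(C4OCCO4)cc3[C@H]2C(=O)OC)cc(OC)c1OCOC | intermediate
11 | methyl (2S,3S)-2-[3,5-dimethoxy-4-(methoxymethoxy)phenyl]-5-(1,3-dioxolan-2-yl)-7-methoxy-2,3-dihydro-1-benzofuran-3-carboxylate (trans) | COc1cc([C@H]2Oc3c(OC)cc(C4OCCO4)cc3[C@@H]2C(=O)OC)cc(OC)c1OCOC | intermediate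
12 | [(2S,3R)-2-[3,5-dimethoxy-4-(methoxymethoxy)phenyl]-5-(1,3-dioxolan-2-yl)-7-methoxy-2,3-dihydro-1-benzofuran-3-yl]methanol (trans) | COc1cc([C@H]2Oc3c(OC)cc(C4OCCO4)cc3[C@@H]2CO)cc(OC)c1OCOC | intermediate
13 | (2S,3R)-2-[3,5-dimethoxy-4-(methoxymethoxy)phenyl]-3-(hydroxymethyl)-7-methoxy-2,3-dihydro-1-benzofuran-5-carbaldehyde | COc1cc([C@H]2Oc3c(OC)cc(C=O)cc3[C@@H]2CO)cc(OC)c1OCOC | intermediate
14 | malonic acid | OC(=O)CC(=O)O | starting material
15 | 2-{[(2S,3R)-2-[3,5-dimethoxy-4-(methoxymethoxy)phenyl]-3-(hydroxymethyl)-7-methoxy-2,3-dihydro-1-benzofuran-5-yl]methylidene}propanedioic acid | COc1cc([C@H]2Oc3c(OC)cc(C=C(C(=O)O)C(=O)O)cc3[C@@H]2CO)cc(OC)c1OCOC | intermediate (not isolated)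
16 | (2E)-3-[(2S,3R)-2-[3,5-dimethoxy-4-(methoxymethoxy)phenyl]-3-(hydroxymethyl)-7-methoxy-2,3-dihydro-1-benzofuran-5-yl]prop-2-enoic acid | COc1cc([C@H]2Oc3c(OC)cc(/C=C/C(=O)O)cc3[C@@H]2CO)cc(OC)c1OCOC | intermediate
17 | (2E)-3-[(2S,3R)-2-(4-hydroxy-3,5-dimethoxyphenyl)-3-(hydroxymethyl)-7-methoxy-2,3-dihydro-1-benzofuran-5-yl]prop-2-enoic acid | COc1cc([C@H]2Oc3c(OC)cc(/C=C/C(=O)O)cc3[C@@H]2CO)cc(OC)c1O | target

**Count**

Total steps: 11. Longest linear sequence: 9 steps (1, 2, 3, 6, 7, 8, 9, 10, 11).

**Steps most likely to fail**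

Step 6. Three processes could defeat it. CO insertion into the aryl–palladium bond and methanolysis may outrun the intermolecular insertion of the benzofuran. The C3 palladium may lose its configuration or be eliminated in an anti sense, so that the furan ring rearomatises. Face selection by the ligand may be poor. The fallback uses the known enantioselective, cis-selective intramolecular C–H insertion of an aryldiazoacetate; it sets out from 9 and 1 and comes back at 10.
Iodine–magnesium exchange on 9 (iPrMgCl·LiCl, THF) would give [3,5-dimethoxy-4-(methoxymethoxy)phenyl]magnesium chloride F1, which would be quenched with paraformaldehyde to [3,5-dimethoxy-4-(methoxymethoxy)phenyl]methanol F2. Mitsunobu etherification of the phenol of 1 with F2 (PPh3, DIAD, THF) would give 4-{[3,5-dimethoxy-4-(methoxymethoxy)phenyl]methoxy}-3-iodo-5-methoxybenzaldehyde F3, and acetalisation (ethylene glycol, PPTS, benzene, reflux) its dioxolane 2-(4-{[3,5-dimethoxy-4-(methoxymethoxy)phenyl]methoxy}-3-iodo-5-methoxyphenyl)-1,3-dioxolane F4. Palladium-catalysed coupling with the Reformatsky reagent BrZnCH2CO2Me (Pd(dba)2, Q-Phos, THF) would give methyl 2-[2-{[3,5-dimethoxy-4-(methoxymethoxy)phenyl]methoxy}-5-(1,3-dioxolan-2-yl)-3-methoxyphenyl]acetate F5, and diazo transfer (p-ABSA, DBU, MeCN) methyl 2-diazo-2-[2-{[3,5-dimethoxy-4-(methoxymethoxy)phenyl]methoxy}-5-(1,3-dioxolan-2-yl)-3-methoxyphenyl]acetate F6. Dirhodium tetrakis[N-phthaloyl-(R)-tert-leucinate], Rh2(R-PTTL)4 (or its mirror image, as the sense of induction requires), in toluene at low temperature should then insert the carbene into the benzylic C–H bond of the ether and close the dihydrofuran ring to the cis ester 10.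

Step 7. The ester enolate may expel the ring phenoxide (beta-elimination, the reverse of an oxa-Michael addition); the ring-opened cinnamate is achiral and would re-close without selectivity, which would erode the enantiomeric purity. The fallback avoids any enolate by correcting C2 under acid while C3 stays untouched; it sets out from 6 and 9 and comes back at 13.
Step 6 run with the mirror-image ligand would give methyl (2R,3S)-2-[3,5-dimethoxy-4-(methoxymethoxy)phenyl]-5-(1,3-dioxolan-2-yl)-7-methoxy-2,3-dihydro-1-benzofuran-3-carboxylate F7, in which C3 already has the spatial arrangement of the target. LiBH4 reduction would give the cis alcohol [(2R,3R)-2-[3,5-dimethoxy-4-(methoxymethoxy)phenyl]-5-(1,3-dioxolan-2-yl)-7-methoxy-2,3-dihydro-1-benzofuran-3-yl]methanol F8. Treatment with 2 M aq. HCl in THF at 50 °C should remove both acetals and equilibrate C2 through reversible heterolysis of the benzylic C2–O1 bond (para-hydroxybenzyl cation, as in the acid-catalysed ring closures that give trans-2-aryl-dihydrobenzofurans), giving (2S,3R)-2-(4-hydroxy-3,5-dimethoxyphenyl)-3-(hydroxymethyl)-7-methoxy-2,3-dihydro-1-benzofuran-5-carbaldehyde F9. Selective re-protection of the phenol (MOMCl, K2CO3, acetone) would then give 13.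

Step 4. Iodine may oxidise the very electron-rich phenol (oxidative coupling to the diphenoquinone), and some iodination may occur at C3 next to a methoxy group. The fallback halogenates with a less oxidising reagent and exchanges the halogen afterwards; it sets out from 7 and comes back at 9.
Bromination with NBS (CHCl3, low temperature), a well-established para bromination of this phenol, would give 4-bromo-2,6-dimethoxyphenol F10. Protection (MOMCl, iPr2NEt, CH2Cl2) would give 5-bromo-1,3-dimethoxy-2-(methoxymethoxy)benzene F11, and copper-catalysed bromide–iodide exchange (aromatic Finkelstein reaction: CuI, NaI, N,N'-dimethylethylenediamine, dioxane, 110 °C) would give 9.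

**Further compounds**

F1 | step 6 | [3,5-dimethoxy-4-(methoxymethoxy)phenyl]magnesium chloride (not isolated) | COCOc1c(OC)cc([Mg]Cl)cc1OC
F2 | step 6 | [3,5-dimethoxy-4-(methoxymethoxy)phenyl]methanol | COCOc1c(OC)cc(CO)cc1OC
F3 | step 6 | 4-{[3,5-dimethoxy-4-(methoxymethoxy)phenyl]methoxy}-3-iodo-5-methoxybenzaldehyde | COCOc1c(OC)cc(COc2c(I)cc(C=O)cc2OC)cc1OC
F4 | step 6 | 2-(4-{[3,5-dimethoxy-4-(methoxymethoxy)phenyl]methoxy}-3-iodo-5-methoxyphenyl)-1,3-dioxolane | COCOc1c(OC)cc(COc2c(I)cc(C3OCCO3)cc2OC)cc1OC
F5 | step 6 | methyl 2-[2-{[3,5-dimethoxy-4-(methoxymethoxy)phenyl]methoxy}-5-(1,3-dioxolan-2-yl)-3-methoxyphenyl]acetate | COCOc1c(OC)cc(COc2c(CC(=O)OC)cc(C3OCCO3)cc2OC)cc1OC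
F6 | step 6 | methyl 2-diazo-2-[2-{[3,5-dimethoxy-4-(methoxymethoxy)phenyl]methoxy}-5-(1,3-dioxolan-2-yl)-3-methoxyphenyl]acetate | COCOc1c(OC)cc(COc2c(C(=[N+]=[N-])C(=O)OC)cc(C3OCCO3)cc2OC)cc1OC
F7 | step 7 | methyl (2R,3S)-2-[3,5-dimethoxy-4-(methoxymethoxy)phenyl]-5-(1,3-dioxolan-2-yl)-7-methoxy-2,3-dihydro-1-benzofuran-3-carboxylate (cis, enantiomer of 10) | COc1cc([C@@H]2Oc3c(OC)cc(C4OCCO4)cc3[C@@H]2C(=O)OC)cc(OC)c1OCOC
F8 | step 7 | [(2R,3R)-2-[3,5-dimethoxy-4-(methoxymethoxy)phenyl]-5-(1,3-dioxolan-2-yl)-7-methoxy-2,3-dihydro-1-benzofuran-3-yl]methanol (cis) | COc1cc([C@@H]2Oc3c(OC)cc(C4OCCO4)cc3[C@@H]2CO)cc(OC)c1OCOC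
F9 | step 7 | (2S,3R)-2-(4-hydroxy-3,5-dimethoxyphenyl)-3-(hydroxymethyl)-7-methoxy-2,3-dihydro-1-benzofuran-5-carbaldehyde | COc1cc([C@H]2Oc3c(OC)cc(C=O)cc3[C@@H]2CO)cc(OC)c1O
F10 | step 4 | 4-bromo-2,6-dimethoxyphenol | COc1cc(Br)cc(OC)c1O
F11 | step 4 | 5-bromo-1,3-dimethoxy-2-(methoxymethoxy)benzene | COCOc1c(OC)cc(Br)cc1OC
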